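## Retrosynthetic overview

1. Target 36 ⇐ Horner–Wadsworth–Emmons methylenation (CH2O) of α-phosphono lactone 35 ⇐ hydrogenation of bicyclic diene 34.
2. 34 ⇐ double ring-closing metathesis of tetraene ester 33: C13=C14 closes the seven-membered lactone, C9=C10 closes the 14-membered carbocycle (key macrocyclisation).
3. 33 ⇐ ester bond C16–O–C12 between α-phosphono acid 23 and tertiary alcohol 29, then the C8 vinyl carbinol is unveiled from a masked diol.
4. 23 ⇐ oxolane aldehyde 6 (from (R)-linalool; epoxidation/5-exo opening sets C7, C8) + zinc reagent of iodo ester 14 (C1 by Ir allylic alkylation), with C3 set in the coupling; 29 ⇐ enynol 24 by asymmetric epoxidation and Payne/ylide homologation (C11, C12).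
5. Ring order: oxolane (step 2) → temporary δ-lactone (step 9, opened in step 11) → ε-lactone, then carbocycle (both in step 21).

Assumption: atoms are labelled by cembrane numbering (C1 = ring CH carrying C15; C3, C11 = CHOAc; C4, C7 = oxolane carbons; C8 = tertiary carbinol; C12 = lactone C–O carbon; C16 = lactone C=O; C17 = exocyclic CH2), and each chiral ligand is named for the facial sense expected from its usual model, the mirror-image ligand being used if a first run shows the opposite sense.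

## Route

Step 1
Reactants: 1 (R)-linalool
Product: 2 (2E,6R)-2,6-dimethylocta-2,7-diene-1,6-diol
Conditions: SeO2 (0.3 equiv), t-BuOOH (2 equiv), CH2Cl2, 0 °C to rt
Reagents that add atoms: tert-butyl hydroperoxide CC(C)(C)OO
Why: Selenium dioxide allylic oxidation (ene reaction, then [2,3]-shift) hydroxylates only the E-methyl of the trisubstituted alkene and leaves the chiral-pool carbinol C4 (R) untouched.

Step 2
Reactants: 2 (2E,6R)-2,6-dimethylocta-2,7-diene-1,6-diol
Product: 4 (2R)-2-[(2S,5R)-5-ethenyl-5-methyloxolan-2-yl]propane-1,2-diol, via epoxy diol 3 (not isolated)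
Conditions: Ti(OiPr)4 (0.2 equiv), D-(−)-diethyl tartrate (0.25 equiv), t-BuOOH, 4 Å MS, CH2Cl2, −20 °C; then CSA (0.1 equiv), 0 °C
Reagents that add atoms: tert-butyl hydroperoxide CC(C)(C)OO
Why: Sharpless asymmetric epoxidation (reagent control) gives the (7R,8R)-epoxide, which the tertiary C4 hydroxyl opens 5-exo at C7 with inversion (acid-catalysed epoxide-opening cyclisation), fixing C7 as S and C8 as R on a 2,5-cis oxolane.

Step 3
Reactants: 4 (2R)-2-[(2S,5R)-5-ethenyl-5-methyloxolan-2-yl]propane-1,2-diol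
Product: 5 (4R)-4-[(2S,5R)-5-ethenyl-5-methyloxolan-2-yl]-2,2,4-trimethyl-1,3-dioxolane
Conditions: Me2C(OMe)2, PPTS (cat.), CH2Cl2, rt
Reagents that add atoms: 2,2-dimethoxypropane COC(C)(C)OC
Why: Acid-catalysed transketalisation masks the 1,2-diol as an acetonide so that only the vinyl group is left for cleavage; no stereocentre is touched.

Step 4
Reactants: 5 (4R)-4-[(2S,5R)-5-ethenyl-5-methyloxolan-2-yl]-2,2,4-trimethyl-1,3-dioxolane
Product: 6 (2R,5S)-2-methyl-5-[(4R)-2,2,4-trimethyl-1,3-dioxolan-4-yl]oxolane-2-carbaldehyde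
Conditions: O3, CH2Cl2, −78 °C; then PPh3, −78 °C to rt
Reagents that add atoms: ozone O=[O+][O-]
Why: Ozonolysis with reductive work-up turns the only alkene into the C3 aldehyde, which cannot epimerise because C4 is quaternary.

Step 5
Reactants: 7 (E)-but-2-ene-1,4-diol
Product: 8 dimethyl (E)-but-2-ene-1,4-diyl biscarbonate
Conditions: ClCO2Me (2.2 equiv), pyridine, CH2Cl2, 0 °C
Reagents that add atoms: methyl chloroformate COC(=O)Cl
Why: Simple acylation gives the allylic carbonate leaving groups needed for the iridium chemistry.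

Step 6
Reactants: 8 dimethyl (E)-but-2-ene-1,4-diyl biscarbonate; 9 dimethyl malonate
Product: 10 dimethyl 2-[(2S)-1-(methoxycarbonyloxy)but-3-en-2-yl]propanedioate
Conditions: [Ir(cod)Cl]2 (2 mol %), (Ra,R,R)-BINOL N,N-bis(1-phenylethyl)phosphoramidite (4 mol %), TBD (8 mol %), THF, rt, salt-free
Reagents that add atoms: none
Why: Iridium-catalysed asymmetric allylic alkylation attacks the substituted allyl terminus, so the branched product forms and the ligand sets C1; the second carbonate is then no longer allylic and stays.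

Step 7
Reactants: 10 dimethyl 2-[(2S)-1-(methoxycarbonyloxy)but-3-en-2-yl]propanedioate
Product: 12 (4R)-4-ethenyloxolan-2-one, via carboxy lactone 11 (not isolated)
Conditions: KOH, MeOH/H2O, rt; HCl to pH 1; then toluene, 110 °C
Reagents that add atoms: potassium hydroxide [K+].[OH-]
Why: Saponification, acid lactonisation of the γ-hydroxy malonic acid and thermal decarboxylation (malonic ester sequence) give the β-vinyl butyrolactone without touching C1.

Step 8
Reactants: 12 (4R)-4-ethenyloxolan-2-one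
Product: 14 ethyl (3R)-3-(iodomethyl)pent-4-enoate, via silyl ester 13 (not isolated)
Conditions: Me3SiI (1.3 equiv), CH2Cl2, rt; then EtOH, 0 °C to rt
Reagents that add atoms: iodotrimethylsilane C[Si](C)(C)I; ethanol CCO
Why: Iodide opens the O-silylated lactone at the alkyl C–O bond (SN2), and ethanolysis turns the silyl ester into the ethyl ester; C1 is not involved.

Step 9
Reactants: 14 ethyl (3R)-3-(iodomethyl)pent-4-enoate; 6 (2R,5S)-2-methyl-5-[(4R)-2,2,4-trimethyl-1,3-dioxolan-4-yl]oxolane-2-carbaldehyde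
Product: 17 (4R,6R)-4-ethenyl-6-[(2R,5S)-2-methyl-5-[(4R)-2,2,4-trimethyl-1,3-dioxolan-4-yl]oxolan-2-yl]oxan-2-one, via diorganozinc 15 (not isolated), via hydroxy ester 16 (not isolated)
Conditions: Et2Zn (neat), CuI (0.3 mol %), 50 °C, then volatiles removed; Ti(OiPr)4 (2 equiv), (1S,2S)-N,N'-bis(trifluoromethylsulfonyl)cyclohexane-1,2-diamine (8 mol %), toluene, −20 °C, add 6; aq. NH4Cl; then PPTS (cat.), toluene, 60 °C
Reagents that add atoms: none
Why: Knochel iodine–zinc exchange gives an ester-tolerant diorganozinc that adds to the aldehyde under chiral bis-sulfonamide/titanium control (catalyst-controlled carbonyl alkylation) to set C3 as R, and the δ-hydroxy ester then lactonises.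

Step 10
Reactants: 17 (4R,6R)-4-ethenyl-6-[(2R,5S)-2-methyl-5-[(4R)-2,2,4-trimethyl-1,3-dioxolan-4-yl]oxolan-2-yl]oxan-2-one
Product: 19 3-(diethoxyphosphoryl) derivative of lactone 17 (C15 epimers), via enol phosphate 18 (not isolated)
Conditions: LDA (1.1 equiv), THF, −78 °C; ClP(O)(OEt)2; then LDA (2.2 equiv), −78 to 0 °C; aq. NH4Cl
Reagents that add atoms: diethyl chlorophosphate CCOP(=O)(Cl)OCC
Why: Wiemer sequence (O-phosphorylation of the lactone enolate, then base-induced 1,3-phosphoryl shift from O to C) installs the phosphonate that later carries the exocyclic methylene; the new C15 centre is inconsequential.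

Step 11
Reactants: 19 3-(diethoxyphosphoryl) derivative of lactone 17
Product: 22 allyl ester of the ring-opened C3-acetoxy α-phosphono acid, via lithium carboxylate 20 (not isolated), via hydroxy allyl ester 21 (not isolated)
Conditions: LiOH, THF/H2O, rt; buffer to pH 8, evaporate; allyl bromide, DMF, rt; then Ac2O, DMAP, pyridine, rt
Reagents that add atoms: lithium hydroxide [Li+].[OH-]; allyl bromide C=CCBr; acetic anhydride CC(=O)OC(C)=O
Why: Saponification opens the δ-lactone, SN2 O-allylation caps the carboxylate so that DMAP-catalysed acetylation of the freed C3 hydroxyl cannot relactonise; no stereocentre changes.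

Step 12
Reactants: 22 allyl ester of the C3-acetoxy α-phosphono acid
Product: 23 C3-acetoxy α-phosphono carboxylic acid (free acid of 22)
Conditions: Pd(PPh3)4 (5 mol %), morpholine, THF, rt
Reagents that add atoms: none
Why: Tsuji–Trost deallylation frees the acid under neutral conditions that spare both the acetate and the acetonide.

Step 13
Reactants: 24 (2E)-3-methylpent-2-en-4-yn-1-ol
Product: 25 (2E)-3-methylpenta-2,4-dien-1-ol
Conditions: H2 (1 atm), Pd/CaCO3 poisoned with Pb(OAc)2, quinoline, EtOAc, rt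
Reagents that add atoms: none
Why: Lindlar semihydrogenation stops at the terminal alkene and keeps the E-trisubstituted alkene.

Step 14
Reactants: 25 (2E)-3-methylpenta-2,4-dien-1-ol
Product: 26 [(2R,3R)-3-ethenyl-3-methyloxiran-2-yl]methanol
Conditions: Ti(OiPr)4 (0.1 equiv), D-(−)-diethyl tartrate (0.12 equiv), t-BuOOH, 4 Å MS, CH2Cl2, −20 °C
Reagents that add atoms: tert-butyl hydroperoxide CC(C)(C)OO
Why: Sharpless asymmetric epoxidation acts only on the allylic-alcohol alkene and sets C12 (R) by reagent control.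

Step 15
Reactants: 26 [(2R,3R)-3-ethenyl-3-methyloxiran-2-yl]methanol
Product: 28 (3R,4S)-3-methylhexa-1,5-diene-3,4-diol, via Payne epoxide 27 (not isolated)
Conditions: trimethylsulfonium iodide (3.5 equiv), n-BuLi (3.3 equiv), THF, −10 °C to rt
Reagents that add atoms: trimethylsulfonium iodide C[S+](C)C.[I-]
Why: Payne rearrangement moves the epoxide to the terminus with inversion at C11 (giving S), and dimethylsulfonium methylide opens it and eliminates (one-carbon epoxide-to-allylic-alcohol homologation); C12 keeps its oxygen and stays R.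

Step 16
Reactants: 28 (3R,4S)-3-methylhexa-1,5-diene-3,4-diol
Product: 29 (3S,4R)-4-hydroxy-4-methylhexa-1,5-dien-3-yl acetate
Conditions: Ac2O (1.1 equiv), pyridine, DMAP (cat.), CH2Cl2, 0 °C
Reagents that add atoms: acetic anhydride CC(=O)OC(C)=O
Why: Acylation is selective for the secondary over the tertiary hydroxyl, which installs the final C11 acetate.

Step 17
Reactants: 23 C3-acetoxy α-phosphono carboxylic acid; 29 (3S,4R)-4-hydroxy-4-methylhexa-1,5-dien-3-yl acetate
Product: 30 tertiary ester of acid 23 at the C12 hydroxyl of 29 (triene, acetonide intact)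
Conditions: DCC (1.5 equiv), DMAP (1 equiv), CH2Cl2, 0 °C to rt
Reagents that add atoms: none
Why: Carbodiimide activation of an α-phosphono acid passes through a phosphonoketene, which is small enough to acylate the tertiary allylic alcohol (Steglich-type esterification); no stereocentre is touched.

Step 18
Reactants: 30 tertiary ester (acetonide)
Product: 31 C8,C9-diol of ester 30
Conditions: AcOH/THF/H2O (4:1:1), 40 °C
Reagents that add atoms: none
Why: Mild acetal hydrolysis frees the diol while acetates, phosphonate and the tertiary ester remain.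

Step 19
Reactants: 31 C8,C9-diol of ester 30
Product: 32 C9 aldehyde (tertiary α-hydroxy aldehyde) of ester 30
Conditions: TEMPO (0.1 equiv), PhI(OAc)2 (1.2 equiv), CH2Cl2, rt
Reagents that add atoms: none
Why: Oxoammonium (TEMPO) oxidation takes only the primary alcohol; the tertiary C8 hydroxyl cannot be oxidised.

Step 20
Reactants: 32 C9 aldehyde of ester 30
Product: 33 tetraene ester bearing the C8 vinyl carbinol
Conditions: CH2I2, Zn, Ti(OiPr)4 (1 equiv), THF, rt
Reagents that add atoms: diiodomethane ICI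
Why: Takai-type methylenation with the gem-dizinc reagent is aldehyde-selective and non-basic, so the acidic phosphonoacetate and the acetates survive where a Wittig ylide would not.

Step 21
Reactants: 33 tetraene ester
Product: 34 bicyclic diene (seven-membered lactone with Z C13=C14; 14-membered carbocycle with C9=C10 as E/Z mixture)
Conditions: second-generation Grubbs catalyst (2 × 10 mol %), toluene (0.5 mM), 80 °C, argon sparge
Reagents that add atoms: none
Why: Double ring-closing metathesis: the C1 and C12 vinyl groups close the seven-membered lactone first, then the C8 and C11 vinyl groups close the 14-membered ring at high dilution with loss of ethene; no sp3 centre changes.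

Step 22
Reactants: 34 bicyclic diene
Product: 35 saturated bicyclic α-phosphono lactone
Conditions: H2 (1 atm), [Ir(cod)(PCy3)(py)]PF6 (15 mol %), CH2Cl2, rt
Reagents that add atoms: none
Why: Homogeneous hydroxyl- and carbonyl-directed hydrogenation reduces both hindered disubstituted alkenes without hydrogenolysis of the allylic C–O bonds.

Step 23
Reactants: 35 saturated bicyclic α-phosphono lactone
Product: 36 target CNP0343714.4
Conditions: K2CO3, (CH2O)n, THF, 60 °C
Reagents that add atoms: formaldehyde C=O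
Why: Horner–Wadsworth–Emmons olefination of the phosphonate-stabilised lactone anion with formaldehyde gives the α-methylene lactone under base too weak to cleave the acetates; both C15 epimers converge.

## Compound list

1 | (R)-linalool, (3R)-3,7-dimethylocta-1,6-dien-3-ol | CC(C)=CCC[C@@](C)(O)C=C | starting material
2 | (2E,6R)-2,6-dimethylocta-2,7-diene-1,6-diol | OC/C(C)=C/CC[C@@](C)(O)C=C | intermediate
3 | [(2R,3R)-3-[(3R)-3-hydroxy-3-methylpent-4-en-1-yl]-2-methyloxiran-2-yl]methanol (epoxy diol) | OC[C@@]1(C)O[C@@H]1CC[C@@](C)(O)C=C | intermediate (not isolated)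
4 | (2R)-2-[(2S,5R)-5-ethenyl-5-methyloxolan-2-yl]propane-1,2-diol | C=C[C@@]1(C)CC[C@H](O1)[C@](C)(O)CO | intermediate
5 | (4R)-4-[(2S,5R)-5-ethenyl-5-methyloxolan-2-yl]-2,2,4-trimethyl-1,3-dioxolane | C=C[C@@]1(C)CC[C@H](O1)[C@@]2(C)COC(C)(C)O2 | intermediate
6 | (2R,5S)-2-methyl-5-[(4R)-2,2,4-trimethyl-1,3-dioxolan-4-yl]oxolane-2-carbaldehyde | O=C[C@@]1(C)CC[C@H](O1)[C@@]2(C)COC(C)(C)O2 | intermediate
7 | (E)-but-2-ene-1,4-diol | OC/C=C/CO | starting material
8 | dimethyl (E)-but-2-ene-1,4-diyl biscarbonate | COC(=O)OC/C=C/COC(=O)OC | intermediate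
9 | dimethyl malonate | COC(=O)CC(=O)OC | starting material
10 | dimethyl 2-[(2S)-1-(methoxycarbonyloxy)but-3-en-2-yl]propanedioate | COC(=O)OC[C@@H](C=C)C(C(=O)OC)C(=O)OC | intermediate
11 | 2-oxo-4-ethenyloxolane-3-carboxylic acid, vinyl carbon as in 12 (carboxy lactone) | OC(=O)C1[C@H](C=C)COC1=O | intermediate (not isolated)
12 | (4R)-4-ethenyloxolan-2-one | C=C[C@@H]1COC(=O)C1 | intermediate
13 | trimethylsilyl (3R)-3-(iodomethyl)pent-4-enoate (silyl ester) | C[Si](C)(C)OC(=O)C[C@@H](CI)C=C | intermediate (not isolated)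
14 | ethyl (3R)-3-(iodomethyl)pent-4-enoate | CCOC(=O)C[C@@H](CI)C=C | intermediate
15 | bis[(2R)-2-(2-ethoxy-2-oxoethyl)but-3-en-1-yl]zinc (diorganozinc) | CCOC(=O)C[C@@H](C[Zn]C[C@H](CC(=O)OCC)C=C)C=C | intermediate (not isolated)
16 | ethyl (3R,5R)-3-ethenyl-5-hydroxy-5-[(2R,5S)-2-methyl-5-[(4R)-2,2,4-trimethyl-1,3-dioxolan-4-yl]oxolan-2-yl]pentanoate (hydroxy ester) | CCOC(=O)C[C@H](C=C)C[C@@H](O)[C@@]1(C)CC[C@H](O1)[C@@]2(C)COC(C)(C)O2 | intermediate (not isolated)
17 | (4R,6R)-4-ethenyl-6-[(2R,5S)-2-methyl-5-[(4R)-2,2,4-trimethyl-1,3-dioxolan-4-yl]oxolan-2-yl]oxan-2-one | O=C1C[C@H](C=C)C[C@@H](O1)[C@@]2(C)CC[C@H](O2)[C@@]3(C)COC(C)(C)O3 | intermediate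
18 | diethyl enol phosphate of lactone 17 (O-phosphorylated ketene acetal, stereocentres as in 17) | CCOP(=O)(OCC)OC1=C[C@H](C=C)C[C@@H](O1)[C@@]2(C)CC[C@H](O2)[C@@]3(C)COC(C)(C)O3 | intermediate (not isolated)
19 | 3-(diethoxyphosphoryl) derivative of lactone 17 (C15 epimers, other centres as in 17) | O=C1C(P(=O)(OCC)OCC)[C@H](C=C)C[C@@H](O1)[C@@]2(C)CC[C@H](O2)[C@@]3(C)COC(C)(C)O3 | intermediate
20 | lithium salt of the ring-opened C3-hydroxy α-phosphono acid (lithium carboxylate) | [Li+].[O-]C(=O)C(P(=O)(OCC)OCC)[C@H](C=C)C[C@@H](O)[C@@]1(C)CC[C@H](O1)[C@@]2(C)COC(C)(C)O2 | intermediate (not isolated)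
21 | allyl ester of the C3-hydroxy α-phosphono acid (hydroxy allyl ester) | C=CCOC(=O)C(P(=O)(OCC)OCC)[C@H](C=C)C[C@@H](O)[C@@]1(C)CC[C@H](O1)[C@@]2(C)COC(C)(C)O2 | intermediate (not isolated)
22 | allyl ester of the C3-acetoxy α-phosphono acid (C1, C3, C4, C7, C8 as in 17) | C=CCOC(=O)C(P(=O)(OCC)OCC)[C@H](C=C)C[C@@H](OC(C)=O)[C@@]1(C)CC[C@H](O1)[C@@]2(C)COC(C)(C)O2 | intermediate
23 | C3-acetoxy α-phosphono carboxylic acid (free acid of 22) | OC(=O)C(P(=O)(OCC)OCC)[C@H](C=C)C[C@@H](OC(C)=O)[C@@]1(C)CC[C@H](O1)[C@@]2(C)COC(C)(C)O2 | intermediate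
24 | (2E)-3-methylpent-2-en-4-yn-1-ol | C#C/C(C)=C/CO | starting material
25 | (2E)-3-methylpenta-2,4-dien-1-ol | C=C/C(C)=C/CO | intermediate
26 | [(2R,3R)-3-ethenyl-3-methyloxiran-2-yl]methanol | OC[C@H]1O[C@]1(C)C=C | intermediate
27 | (2R)-2-[(2S)-oxiran-2-yl]but-3-en-2-ol (Payne epoxide, formed as its alkoxide) | C=C[C@@](C)(O)[C@@H]1CO1 | intermediate (not isolated)
28 | (3R,4S)-3-methylhexa-1,5-diene-3,4-diol | C=C[C@@](C)(O)[C@@H](O)C=C | intermediate
29 | (3S,4R)-4-hydroxy-4-methylhexa-1,5-dien-3-yl acetate | C=C[C@@](C)(O)[C@@H](OC(C)=O)C=C | intermediate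
30 | (3S,4R)-3-acetoxy-4-methylhexa-1,5-dien-4-yl ester of acid 23 (acetonide intact) | C=C[C@@](C)(OC(=O)C(P(=O)(OCC)OCC)[C@H](C=C)C[C@@H](OC(C)=O)[C@@]1(C)CC[C@H](O1)[C@@]2(C)COC(C)(C)O2)[C@@H](OC(C)=O)C=C | intermediate
31 | C8,C9-diol obtained from 30 by loss of the acetonide | C=C[C@@](C)(OC(=O)C(P(=O)(OCC)OCC)[C@H](C=C)C[C@@H](OC(C)=O)[C@@]1(C)CC[C@H](O1)[C@](C)(O)CO)[C@@H](OC(C)=O)C=C | intermediate
32 | C9 aldehyde of 31 (tertiary α-hydroxy aldehyde) | C=C[C@@](C)(OC(=O)C(P(=O)(OCC)OCC)[C@H](C=C)C[C@@H](OC(C)=O)[C@@]1(C)CC[C@H](O1)[C@](C)(O)C=O)[C@@H](OC(C)=O)C=C | intermediate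
33 | tetraene ester (C8 vinyl carbinol; vinyl groups on C1, C8, C11, C12) | C=C[C@@](C)(OC(=O)C(P(=O)(OCC)OCC)[C@H](C=C)C[C@@H](OC(C)=O)[C@@]1(C)CC[C@H](O1)[C@](C)(O)C=C)[C@@H](OC(C)=O)C=C | intermediate
34 | bicyclic diene: 15-(diethoxyphosphoryl) ε-lactone with Z C13=C14 and E/Z C9=C10, sp3 centres as in the target | CCOP(=O)(OCC)C1C(=O)O[C@]2(C)C=C[C@@H]1C[C@@H](OC(C)=O)[C@@]1(C)CC[C@H](O1)[C@](C)(O)C=C[C@@H]2OC(C)=O | intermediate
35 | saturated bicyclic 15-(diethoxyphosphoryl) lactone (target with P(O)(OEt)2 and H in place of the exocyclic CH2) | CCOP(=O)(OCC)C1C(=O)O[C@]2(C)CC[C@@H]1C[C@@H](OC(C)=O)[C@@]1(C)CC[C@H](O1)[C@](C)(O)CC[C@@H]2OC(C)=O | intermediate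
36 | CNP0343714.4 (1R,3R,4R,7S,8R,11S,12R by the numbering above) | C=C1C(=O)O[C@]2(C)CC[C@@H]1C[C@@H](OC(C)=O)[C@@]1(C)CC[C@H](O1)[C@](C)(O)CC[C@@H]2OC(C)=O | target

## Step count

Total step count: 23.
Longest linear sequence: 15 steps (1–4, 9–12, 17–23; the branch 5–8, 9–12, 17–23 is equally long; the branch 13–16, 17–23 is 11), i.e. 15/23 of the total.

## Steps most likely to fail, with fallbacks

Step 21 (double ring-closing metathesis). Four vinyl groups can pair wrongly, and the macrocyclic closure joins two hindered allylic alkenes. Fallback: set out from triene ester 30, which has only the C1, C11 and C12 vinyl groups, and close the rings one at a time. Metathesis of 30 (second-generation Grubbs catalyst, CH2Cl2, 40 °C) gives the seven-membered unsaturated lactone acetonide F6. AcOH/THF/H2O gives the diol F7, TEMPO/PhI(OAc)2 gives the hydroxy aldehyde F8, and CH2I2/Zn/Ti(OiPr)4 gives the vinyl carbinol F9. F9 has a single possible pairing and is cyclised at high dilution to come back at 34.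

Step 17 (acylation of the tertiary allylic alcohol). If the phosphonoketene route gives mainly N-acylurea or returns 29, change the acyl donor. Fallback: set out from acid 23; 2,2'-dipyridyl disulfide/PPh3 gives the S-(pyridin-2-yl) thioester F5. AgOSO2CF3 in toluene then drives thiophilic acyl transfer to alcohol 29 (Gerlach–Masamune type activation) and the route comes back at 30.

Step 9 (catalyst-controlled alkylzinc addition to a hindered α-alkoxy aldehyde). Low conversion or poor control at C3 is possible. Fallback: set out from aldehyde 6 and build C3 as a ketone first. NaClO2/NaH2PO4/2-methylbut-2-ene gives the carboxylic acid F1, and DCC/EtSH/DMAP gives the S-ethyl thioester F2. Iodo ester 14 with Zn/LiCl gives the alkylzinc iodide F3, and Fukuyama coupling of F2 with F3 (PdCl2(PPh3)2, toluene) gives the keto ester F4. Reduction with (S)-2-methyl-CBS-oxazaborolidine/BH3·SMe2 sets C3 (R) by reagent control and gives hydroxy ester 16, which lactonises (PPTS) to come back at 17.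

Further compounds

F1 | step 9 | (2R,5S)-2-methyl-5-[(4R)-2,2,4-trimethyl-1,3-dioxolan-4-yl]oxolane-2-carboxylic acid | OC(=O)[C@@]1(C)CC[C@H](O1)[C@@]2(C)COC(C)(C)O2
F2 | step 9 | S-ethyl thioester of F1 | CCSC(=O)[C@@]1(C)CC[C@H](O1)[C@@]2(C)COC(C)(C)O2
F3 | step 9 | [(2R)-2-(2-ethoxy-2-oxoethyl)but-3-en-1-yl]zinc iodide | CCOC(=O)C[C@@H](C[Zn]I)C=C
F4 | step 9 | keto ester (C3 ketone analogue of hydroxy ester 16) | CCOC(=O)C[C@H](C=C)CC(=O)[C@@]1(C)CC[C@H](O1)[C@@]2(C)COC(C)(C)O2
F5 | step 17 | S-(pyridin-2-yl) thioester of acid 23 | O=C(Sc1ccccn1)C(P(=O)(OCC)OCC)[C@H](C=C)C[C@@H](OC(C)=O)[C@@]1(C)CC[C@H](O1)[C@@]2(C)COC(C)(C)O2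
F6 | step 21 | seven-membered unsaturated lactone from 30 (C13=C14 closed, acetonide and C11 vinyl intact) | CCOP(=O)(OCC)C1C(=O)O[C@](C)(C=C[C@@H]1C[C@@H](OC(C)=O)[C@@]2(C)CC[C@H](O2)[C@@]3(C)COC(C)(C)O3)[C@@H](OC(C)=O)C=C
F7 | step 21 | C8,C9-diol of F6 | CCOP(=O)(OCC)C1C(=O)O[C@](C)(C=C[C@@H]1C[C@@H](OC(C)=O)[C@@]2(C)CC[C@H](O2)[C@](C)(O)CO)[C@@H](OC(C)=O)C=C
F8 | step 21 | C9 aldehyde of F7 | CCOP(=O)(OCC)C1C(=O)O[C@](C)(C=C[C@@H]1C[C@@H](OC(C)=O)[C@@]2(C)CC[C@H](O2)[C@](C)(O)C=O)[C@@H](OC(C)=O)C=C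
F9 | step 21 | C8 vinyl carbinol of the seven-membered lactone (diene for the macrocyclic closure) | CCOP(=O)(OCC)C1C(=O)O[C@](C)(C=C[C@@H]1C[C@@H](OC(C)=O)[C@@]2(C)CC[C@H](O2)[C@](C)(O)C=C)[C@@H](OC(C)=O)C=C
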